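**Retrosynthetic overview**
1. Target ⇐ face-selective hydrogenation of a C-10 alkyl cyclohexene (sets the last stereocentre) and acetal removal ⇐ B-alkyl Suzuki coupling of one regiodefined tetracyclic enol triflate with the oct-7-enyl ether of benzylidene-protected glycerol.
2. Enol triflate ⇐ conjugate reduction and O-triflation of a tetracyclic enone ⇐ allylic alcohol ⇐ enantioselective base-mediated rearrangement of a meso epoxide (absolute configuration enters here).
3. Meso epoxide ⇐ meso cyclohexene-fused [3]-ladderane ⇐ ladderene ⇐ one-operation polyene zip of a folded cyclic triene: thermal 6π closure (cyclobutane A), then photochemical 4π closure (cyclobutanes B and C).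
4. Cyclic triene ⇐ cyclooctatetraene dianion + (Z)-1,4-dichlorobut-2-ene (six-membered ring).
5. Ring order: six-membered ring → ring A → rings B and C together.

Assumption: the ladder is presumed to arise in nature from a folded polyunsaturated chain whose C=C units are stitched into the cyclobutane rungs in one cascade; step 2 copies this as a cascade ring closure of a folded conjugated triene, and the configuration aimed for is that of the given SMILES.

Numbering: ring atoms follow tetracyclo[6.4.0.0(2,7).0(3,6)]dodecane ("ladder core"; all ring fusions cis, neighbouring rings anti). Ring A = C1, C2, C7, C8; ring B = C2, C3, C6, C7; ring C = C3–C6; the side chain sits on C10. Absolute configurations are those of the SMILES.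

**Step 1**
Reactants: 1 cyclooctatetraene; 2 (Z)-1,4-dichlorobut-2-ene
Product: 4 cis-bicyclo[6.4.0]dodeca-2,4,6,10-tetraene (meso), via dipotassium cyclooctatetraenide 3 (not isolated)
Conditions: K (2.1 equiv), THF, rt; then 2, −78 °C to rt
Reagents that add atoms: none
Why: Twofold SN2 alkylation of the aromatic cyclooctatetraene dianion (the annulation with α,ω-dihalides); after the first C–C bond the cyclooctatrienyl anion closes the six-membered ring on the same face, so H-1 and H-8 are cis.

**Step 2**
Reactants: 4 cis-bicyclo[6.4.0]dodeca-2,4,6,10-tetraene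
Product: 6 ladder-core-4,10-diene (meso ladderene), via cis-anti-cis-tricyclo[6.4.0.0(2,7)]dodeca-3,5,10-triene 5 (not isolated)
Conditions: hν (300 nm, Pyrex), heptane (0.01 M), 75 °C, Ar
Reagents that add atoms: none
Why: Thermal disrotatory 6π electrocyclisation (cyclooctatriene–bicyclo[4.2.0]octadiene valence tautomerism) reversibly gives the less crowded cis,anti,cis diene 5, whose cyclohexa-1,3-diene cannot ring-open because of the cis-fused cyclobutane and instead undergoes photochemical disrotatory 4π closure (cyclohexadiene to bicyclo[2.2.0]hexene) folding away from ring A, so rings A, B and C and six stereocentres form cis,anti,cis,anti,cis in one operation.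

**Step 3**
Reactants: 6 ladder-core-4,10-diene
Product: 7 ladder-core-10-ene (meso)
Conditions: KO2C–N=N–CO2K (2 equiv), AcOH, MeOH, 0 °C
Reagents that add atoms: none
Why: Diimide reduction (concerted syn H2 transfer) is far faster for the strained cyclobutene than for the cyclohexene and leaves the strained σ-frame alone; no stereocentre is formed.

**Step 4**
Reactants: 7 ladder-core-10-ene
Product: 8 10,11-epoxy-ladder-core (meso; oxygen on the face of H-1/H-8, trans to ring A)
Conditions: mCPBA, CH2Cl2, 0 °C to rt; chromatography to remove the minor face isomer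
Reagents that add atoms: mCPBA (3-chloroperoxybenzoic acid), OOC(=O)c1cccc(Cl)c1
Why: Prilezhaev epoxidation with concerted syn oxygen transfer to the alkene face opposite ring A (only the pseudo-axial H of C-1/C-8 lies on that face, a pseudo-axial cyclobutane bond on the other), which sets C-10 and C-11 and leaves the compound meso.

**Step 5**
Reactants: 8 10,11-epoxy-ladder-core
Product: 9 (10S)-ladder-core-11-en-10-ol (OH on the face of H-1/H-8)
Conditions: (S)-2-(pyrrolidin-1-ylmethyl)pyrrolidine (1.7 equiv), n-BuLi (1.6 equiv), THF, 0 °C; then 8, 0 °C to rt, 12 h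
Reagents that add atoms: none
Why: Enantioselective rearrangement of a meso epoxide to an allylic alcohol by a chiral lithium amide (syn β-elimination): the base removes the pseudo-axial H-12 syn to oxygen and not its enantiotopic partner H-9, in the sense cyclohexene oxide → (S)-cyclohex-2-en-1-ol for this antipode, which fixes the absolute configuration of the six ladder stereocentres relative to the oxygenated carbon, while C-10 keeps the epoxide configuration.

**Step 6**
Reactants: 9 (10S)-ladder-core-11-en-10-ol
Product: 10 ladder-core-11-en-10-one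
Conditions: (n-Pr4N)RuO4 (5 mol %), NMO, 4 Å MS, CH2Cl2, rt
Reagents that add atoms: none
Why: Ley–Griffith oxidation of the allylic alcohol; the carbinol centre is erased on purpose, the enone being chiral only through the position of C=O and C=C relative to the ladder, and no base is present that could touch the γ-centre C-1.

**Step 7**
Reactants: 10 ladder-core-11-en-10-one
Product: 12 ladder-core-10-en-10-yl trifluoromethanesulfonate, via lithium enolate 11 (not isolated)
Conditions: LiBH(sec-Bu)3 (1.05 equiv), THF, −78 °C; then PhNTf2, −78 to 0 °C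
Reagents that add atoms: N-phenylbis(trifluoromethanesulfonimide), FC(F)(F)S(=O)(=O)N(c1ccccc1)S(=O)(=O)C(F)(F)F
Why: Conjugate hydride reduction of the β-unsubstituted cyclohexenone places hydride on C-12 and gives the C-10/C-11 enolate only, which O-sulfonylation traps as a single enol triflate regioisomer (reductive enol triflate synthesis); no stereocentre is formed or touched.

**Step 8**
Reactants: 13 cis-2-phenyl-1,3-dioxan-5-ol; 14 8-bromooct-1-ene
Product: 15 cis-5-(oct-7-en-1-yloxy)-2-phenyl-1,3-dioxane
Conditions: NaH, Bu4NI (cat.), DMF, 0 °C to rt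
Reagents that add atoms: none
Why: Williamson ether synthesis on the secondary alkoxide with a primary bromide; the acetal configuration is untouched.

**Step 9**
Reactants: 12 ladder-core-10-en-10-yl trifluoromethanesulfonate; 15 cis-5-(oct-7-en-1-yloxy)-2-phenyl-1,3-dioxane
Product: 17 cis-5-{[8-(ladder-core-10-en-10-yl)octyl]oxy}-2-phenyl-1,3-dioxane, via B-alkyl-9-borabicyclo[3.3.1]nonane 16 (not isolated)
Conditions: 15, 9-BBN-H, THF, rt; then 12, PdCl2(dppf) (5 mol %), K3PO4 (3 M aq), DMF, 50 °C
Reagents that add atoms: none
Why: Anti-Markovnikov hydroboration of the terminal alkene, then Suzuki–Miyaura B-alkyl coupling with the alkenyl triflate (oxidative addition to zerovalent palladium, transmetalation, reductive elimination) joins C-10 to the C8 chain; no stereocentre is formed.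

**Step 10**
Reactants: 17 cis-5-{[8-(ladder-core-10-en-10-yl)octyl]oxy}-2-phenyl-1,3-dioxane
Product: 19 2-{[8-(ladder-core-10-yl)octyl]oxy}propane-1,3-diol (CNP0193334.1), via benzylidene-protected ether 18 (not isolated)
Conditions: H2 (1 atm), [Ir(cod)(PCy3)(py)]PF6 (5 mol %), CH2Cl2, 0 °C to rt; then AcOH/H2O (4:1), 45 °C
Reagents that add atoms: none
Why: Iridium-catalysed homogeneous hydrogenation adds both hydrogens syn to the face of the trisubstituted ring alkene opposite ring A (in either half-chair the pseudo-axial cyclobutane bond shields the ring A face), so H-10 ends cis to H-1/H-8 and the chain cis to the cyclobutane as in the target, and mild acid hydrolysis then removes the benzylidene acetal.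

**Compound list**
1 | cyclooctatetraene | C1=CC=CC=CC=C1 | starting material
2 | (Z)-1,4-dichlorobut-2-ene | ClC/C=C\CCl | starting material
3 | dipotassium cyclooctatetraenide | [K+].[K+].[CH-]1C=CC=C[CH-]C=C1 | intermediate
4 | cis-bicyclo[6.4.0]dodeca-2,4,6,10-tetraene (meso) | C1=CC[C@@H]2[C@H](C1)/C=C\C=C/C=C\2 | intermediate
5 | cis,anti,cis-tricyclo[6.4.0.0(2,7)]dodeca-3,5,10-triene (meso) | C1=CC[C@@H]2[C@H](C1)[C@H]1C=CC=C[C@@H]21 | intermediate
6 | ladder-core-4,10-diene (meso) | C1=CC[C@@H]2[C@H](C1)[C@H]1[C@@H]3C=C[C@@H]3[C@@H]21 | intermediate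
7 | ladder-core-10-ene (meso) | C1=CC[C@@H]2[C@H](C1)[C@H]1[C@@H]3CC[C@@H]3[C@@H]21 | intermediate
8 | 10,11-epoxy-ladder-core (meso), oxygen on the H-1/H-8 face | O1[C@@H]2[C@H]1C[C@@H]3[C@H](C2)[C@H]2[C@@H]4CC[C@@H]4[C@@H]32 | intermediate
9 | (10S)-ladder-core-11-en-10-ol, OH on the H-1/H-8 face | O[C@@H]1C=C[C@@H]2[C@H](C1)[C@H]1[C@@H]3CC[C@@H]3[C@@H]21 | intermediate
10 | ladder-core-11-en-10-one | O=C1C=C[C@@H]2[C@H](C1)[C@H]1[C@@H]3CC[C@@H]3[C@@H]21 | intermediate
11 | lithium ladder-core-10-en-10-olate | [Li+].[O-]C1=CC[C@@H]2[C@H](C1)[C@H]1[C@@H]3CC[C@@H]3[C@@H]21 | intermediate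
12 | ladder-core-10-en-10-yl trifluoromethanesulfonate | FC(F)(F)S(=O)(=O)OC1=CC[C@@H]2[C@H](C1)[C@H]1[C@@H]3CC[C@@H]3[C@@H]21 | intermediate
13 | cis-2-phenyl-1,3-dioxan-5-ol | O[C@H]1CO[C@@H](c2ccccc2)OC1 | starting material
14 | 8-bromooct-1-ene | C=CCCCCCCBr | starting material
15 | cis-5-(oct-7-en-1-yloxy)-2-phenyl-1,3-dioxane | C=CCCCCCCO[C@H]1CO[C@@H](c2ccccc2)OC1 | intermediate
16 | cis-5-{[8-(9-borabicyclo[3.3.1]nonan-9-yl)octyl]oxy}-2-phenyl-1,3-dioxane | O([C@H]1CO[C@@H](c2ccccc2)OC1)CCCCCCCCB1C2CCCC1CCC2 | intermediate
17 | cis-5-{[8-(ladder-core-10-en-10-yl)octyl]oxy}-2-phenyl-1,3-dioxane | O([C@H]1CO[C@@H](c2ccccc2)OC1)CCCCCCCCC1=CC[C@@H]2[C@H](C1)[C@H]1[C@@H]3CC[C@@H]3[C@@H]21 | intermediate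
18 | cis-5-{[8-(ladder-core-10-yl)octyl]oxy}-2-phenyl-1,3-dioxane, H-10 cis to H-1/H-8 | O([C@H]1CO[C@@H](c2ccccc2)OC1)CCCCCCCC[C@H]1CC[C@@H]2[C@H](C1)[C@H]1[C@@H]3CC[C@@H]3[C@@H]21 | intermediate
19 | 2-{[8-(ladder-core-10-yl)octyl]oxy}propane-1,3-diol (CNP0193334.1) | OCC(CO)OCCCCCCCC[C@H]1CC[C@@H]2[C@H](C1)[C@H]1[C@@H]3CC[C@@H]3[C@@H]21 | target

**Step count**
Total: 10 steps. Longest linear sequence: 9 steps (steps 1–7, 9, 10); step 8 is the side branch.

**Steps most likely to fail, with fallbacks**

Step 2 (photothermal zip). The triene tautomer 4 also absorbs and has its own photochemistry; 1,5-hydrogen shifts and loss of benzene from 5 can compete. The fallback sets out from 1 and comes back at 7, making steps 1 and 3 unnecessary as well. Compound 1 is reduced (K, liquid NH3/THF; MeOH; then KOt-Bu) to cycloocta-1,3,5-triene F1. F1 is equilibrated at 100 °C with its valence isomer cis-bicyclo[4.2.0]octa-2,4-diene F2, which is freed from F1 by extracting F1 into aqueous AgNO3 (F1 is recycled). F2 alone is irradiated cold (254 nm, pentane, −20 °C) to anti-tricyclo[4.2.0.0(2,5)]oct-3-ene F3, the unsubstituted parent case of the zip. The six-membered ring is then built last by Diels–Alder addition of buta-1,3-diene (sealed tube, 100 °C) to the exo face of the strained cyclobutene of F3, which gives 7 directly with the cis,anti arrangement.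

Step 5 (enantioselective epoxide rearrangement). The ee may fall short, and α-lithiation of the epoxide can divert material to the saturated ketone. The fallback sets out from 8 and comes back at 9, replacing base-mediated elimination by catalytic nucleophilic desymmetrisation. Benzeneselenol opens the meso epoxide at C-11 under a chiral Lewis acid catalyst made in the flask from Ti(OiPr)4, GaMe3 and (R,R)-N,N′-bis(3,5-di-tert-butylsalicylidene)cyclohexane-1,2-diamine (toluene, −40 °C; the ligand antipode is used if the sense proves opposite). This gives the trans-diaxial hydroxy selenide 11-(phenylselanyl)-ladder-core-10-ol F4, whose ee can be raised by recrystallisation. H2O2 (pyridine, CH2Cl2, 0 °C to rt) oxidises F4 to the selenoxide F5, which undergoes syn elimination away from the carbinol carbon (towards H-12) and gives 9.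

Step 10 (face selectivity of the hydrogenation). A moderate preference would leave a C-10 epimer that is hard to separate from 18 or 19. The fallback sets out from 17 and comes back at 18. Hydroboration (BH3·THF, 0 °C; then NaOH, H2O2) places H on C-10 and boron on C-11 syn, on the face opposite ring A, and gives the secondary alcohol cis-5-{[8-(11-hydroxy-ladder-core-10-yl)octyl]oxy}-2-phenyl-1,3-dioxane F6. The epimer from attack on the other face is polar and separable by chromatography at this stage. NaH, CS2, MeI converts F6 into its S-methyl xanthate F7, and Bu3SnH, AIBN (toluene, 80 °C) removes the oxygen function (Barton–McCombie deoxygenation) to give 18, which is hydrolysed as in step 10.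

**Further compounds**
F1 | step 2 | cycloocta-1,3,5-triene | C1=CC=CC=CCC1
F2 | step 2 | cis-bicyclo[4.2.0]octa-2,4-diene | C1C[C@H]2C=CC=C[C@@H]12
F3 | step 2 | anti-tricyclo[4.2.0.0(2,5)]oct-3-ene | C1=C[C@H]2[C@@H]3CC[C@@H]3[C@@H]12
F4 | step 5 | 11-(phenylselanyl)-ladder-core-10-ol, OH on the H-1/H-8 face, selenium on the ring A face | O[C@@H]1[C@@H]([Se]c2ccccc2)C[C@@H]2[C@H](C1)[C@H]1[C@@H]3CC[C@@H]3[C@@H]21
F5 | step 5 | selenoxide of F4 | O[C@@H]1[C@@H]([Se](=O)c2ccccc2)C[C@@H]2[C@H](C1)[C@H]1[C@@H]3CC[C@@H]3[C@@H]21
F6 | step 10 | cis-5-{[8-(11-hydroxy-ladder-core-10-yl)octyl]oxy}-2-phenyl-1,3-dioxane, OH and H-10 on the H-1/H-8 face | O([C@H]1CO[C@@H](c2ccccc2)OC1)CCCCCCCC[C@H]1[C@H](O)C[C@@H]2[C@H](C1)[C@H]1[C@@H]3CC[C@@H]3[C@@H]21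
F7 | step 10 | S-methyl xanthate of F6 | O([C@H]1CO[C@@H](c2ccccc2)OC1)CCCCCCCC[C@H]1[C@H](OC(=S)SC)C[C@@H]2[C@H](C1)[C@H]1[C@@H]3CC[C@@H]3[C@@H]21
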